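Compound numbers refer to the list after the steps. Labdane numbering is used for every atom (C17 on C8, C18/C19 on C4, C20 on C10).

## Analysis of the target

Target 28 is a labdane. It has a trans-fused decalin with a gem-dimethyl group at C4, a tetrasubstituted C8=C9 alkene in ring B, and a five-carbon chain on C9 through C11–C12. The chain ends in a 13Z trisubstituted allylic acetate.

The four stereocentres are contiguous on ring B. C10 is quaternary with its methyl β, C5 carries H α, C6 carries an axial β-hydroxyl, and C7 carries a pseudoaxial, allylic α-acetoxy group. The C6 and C7 oxygens are therefore trans-diaxial, and the C6 hydroxyl is syn-axial to both C19 and C20.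

The sensitive points are these:
- The secondary allylic acetate at C7 sits next to a free hydroxyl.
- Any C6 carbonyl precursor is a β,γ-unsaturated ketone that can slip into conjugation.
- The Z alkene must not isomerise.

The hard parts are the quaternary C10 directly attached to a fully substituted alkene carbon, the unequal treatment of three oxygens, and the Z geometry at C13.

The strategy rests on ring B. C8=C9 with its two flanking bonds C7–C8 and C9–C10 is the imprint of an alkyne dienophile, and C10=C5–C6=C7 is the matching diene. C11 on C9 can be a carboxyl carbon tied through oxygen to C1. C1 is a plain CH2 in the target, so the tether oxygen has to be removed afterwards.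

## Retrosynthetic reasoning

**28 to 27 (O-acyl bonds at O7 and O15).** The two acetates are removed last in the retrosynthetic sense. Triol 27 has one primary, one allylic secondary and one doubly syn-axial hydroxyl, so a single acetylation should distinguish them without protecting groups.

**27 to 23 (C7–O bond and the C6 carbinol hydrogen), through 26 and 25.** A ketone at C6 does two jobs. It makes the allylic C7 methylene acidic, so oxygen can be brought in there through the extended enolate. It also lets the hindered axial C6 alcohol be made by hydride delivery to the open α face. The ketone is placed late, in 23, because a β,γ-unsaturated ketone would not survive the hydride and organometallic steps that come before.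

**23 to 18 and 8 (C13–C16 and C11–C12), through 22, 21 and 20.** The Z alkene is traced to the ynoate 21: syn addition of a methyl cuprate puts the new methyl cis to hydrogen, so C12 ends up cis to the ester. The ynoate comes from γ-alkylation of the dianion of 8 with allylic bromide 18. This uses the acid of the tether a second time and makes the alkene geometry a consequence of mechanism. A preformed cyclic Z five-carbon unit was not used, because its geometry would have to survive reductive cleavage of an allylic C–O bond.

**18 to 14 (C6–O and C5–H), through 17.** Hydroboration of the C5=C6 alkene of 14 sets the trans ring fusion and puts oxygen on C6. It is placed after the removal of the C1 oxygen for two reasons. A C6 hydroxyl or ketone could not be carried through the hydride opening of the unsaturated lactone, and a second secondary hydroxyl would compete in the dehydration at C1. Only the C5 configuration matters at this stage, because C6 is oxidised later.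

**14 to 10 (C1–O bond and the lactone acyl–O bond), through 13, 12 and 11.** The tether is dismantled by reducing the lactone to diol 11, masking the primary allylic hydroxyl as acetate 12, eliminating the axial C1 hydroxyl to give 13, and saturating the new disubstituted alkene. An elimination–reduction sequence is preferred to a radical deoxygenation, because a C1 radical sits next to a quaternary carbon that carries two vinyl groups and could rearrange.

**10 to 9 (C9–C10 and C7–C8).** This is the central disconnection. Cutting both bonds opens ring B and the lactone at once and leads back to a monocyclic dienyl ynoate. The forward step must make a quaternary centre at a fully substituted diene terminus and must do so on one face.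

**9 to 7 and 8, and 7 to 6.** The ester bond is trivial. The carbinol centre of 7, which later controls C10, comes from catalytic enantioselective reduction of dienone 6.

**6 to 4, 4 to 2 and 3, 2 to 1.** The cross-conjugated dienone is the product of vinyl addition to vinylogous ester 4 with acidic 1,3-carbonyl transposition. Compound 4 comes from dione 2 and alcohol 3, and 2 comes from C-methylation of commercial 1.

## Alternatives that were turned down

**Alternative 1:** The cut is C8=C9, by ring-closing metathesis. The substrate is triene A2, a ring-A cyclohexane that carries on C10 a 1,1-disubstituted alkene with the complete silylated side chain and on C5 the bis-silyloxy C6–C7 chain ending in an isopropenyl group. The catalyst is RuCl2(=CH-2-iPrOC6H4)(1,3-di-o-tolylimidazolin-2-ylidene), a second-generation Hoveyda–Grubbs catalyst with small N-aryl groups. It would join the two methylene-bearing carbons with loss of the two terminal CH2 groups and give A1.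
- For it: A1 has every carbon and every stereocentre of the target. Desilylation would give triol 27, and the same final acetylation would follow. On the late stage it is clearly shorter than the chosen plan.
- Against it: the closure makes a tetrasubstituted alkene from two 1,1-disubstituted alkenes, one on a quaternary carbon and the other next to a silyloxy-bearing carbon, which is the least favourable metathesis class. The trisubstituted side-chain alkene is a further site for the carbene. A2 also needs C5, C6, C7 and the quaternary C10 set on a flexible, open precursor, so the stereochemical work is moved, not removed.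
- Comparison: the chosen plan sets C10 by intramolecular transfer from one carbinol centre and sets C5–C7 on a rigid bicycle. It pays with more redox steps after the ring is made.

**Alternative 2:** The cut is ring A at C1–C10 and C4–C5. Quinone A3 and diene A4 would combine under a diphenylprolinol-derived B-(o-tolyl)oxazaborolidine activated by triflimide to give the cis-fused enedione A5.
- For it: one catalytic step from two simple components delivers the decalin, the quaternary C10 in the right sense, C17, and carbonyls at C6 and C9. Up to the bicycle it is far shorter than six steps.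
- Against it: A4 carries a cis methyl at the diene terminus, so its reactive s-cis form is strained, and it is acid-sensitive under a strongly acidic catalyst. A5 then needs C5 epimerised, the ring-A alkene removed selectively, and the C7=C8 alkene moved to C8=C9. The C9 carbonyl, flanked by C10 and C8, must accept the whole side chain and lose its oxygen, while the C6 carbonyl of the same enedione is treated differently. That is a long chain of redox and transposition steps on a hindered carbonyl.
- Comparison: in the chosen plan C11 is on C9 and the alkene is at C8=C9 from the moment ring B closes.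

**Alternative 3:** The cut is C6–C7. Activated zinc inserts into the allylic bromide of bromo aldehyde A6, and the γ-carbon of the zinc dienolate adds to the aldehyde to give hydroxy ester A7.
- For it: α-attack would give a four-membered ring, so ring size enforces γ-attack. A7 has C8=C9, C11 at the ester level, the C6 oxygen and no oxygen at C1. One hydride reduction would convert A7 into diol 17, so after its key step this route is about five steps shorter than the chosen one.
- Against it: A6 must be made enantiopure with a trans pair of adjacent centres, an epimerisable aldehyde-bearing C5 and a quaternary C10 that carries a tetrasubstituted alkylidene ester of defined geometry. An aldehyde and an allylic bromide must coexist in it. Building that ring-A piece is the real problem and is likely to cost more steps than it saves.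
- Comparison: the chosen plan reaches its cyclisation substrate in five routine steps with one catalytic asymmetric reduction, and it accepts the later removal of the C1 oxygen as the price.

Key step: step 6

**Remarks on the chemistry.**
- The C15 intermediates are named as drimanes, whose ring and C11 locants coincide with the labdane ones; α/β have the usual meaning with the C10 methyl β.
- The (R)-oxazaborolidine is assigned as the catalyst that gives (S)-7 on the usual model in which the fully substituted alkenyl carbon of 6 is the large group.

## Route

Step 1
Reactants: 1 4,4-dimethylcyclohexane-1,3-dione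
Product: 2 2,4,4-trimethylcyclohexane-1,3-dione
Conditions: MeI, NaOH, H2O–1,4-dioxane, 65 °C
Reagents that add atoms: iodomethane, CI
Why: C-alkylation of the stabilised 1,3-dione enolate at the carbon between the carbonyls; aqueous base favours C- over O-methylation and the mono-methyl product is removed from the equilibrium as its own enolate.

Step 2
Reactants: 2 2,4,4-trimethylcyclohexane-1,3-dione; 3 2-methylpropan-1-ol
Product: 4 3-isobutoxy-2,6,6-trimethylcyclohex-2-en-1-one
Conditions: TsOH·H2O (cat.), benzene, reflux, Dean–Stark
Reagents that add atoms: none
Why: Acid-catalysed vinylogous ester formation; the alcohol should condense at the carbonyl remote from the gem-dimethyl group, so the ketone that remains is the hindered one next to the quaternary carbon, as the next step requires.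

Step 3
Reactants: 4 3-isobutoxy-2,6,6-trimethylcyclohex-2-en-1-one
Product: 6 2,4,4-trimethyl-3-vinylcyclohex-2-en-1-one, via vinyl carbinol adduct 5 (not isolated)
Conditions: CH2=CHMgBr, THF, 0 °C → rt; then 1 M HCl, rt
Reagents that add atoms: vinylmagnesium bromide, C=C[Mg]Br; water, O
Why: 1,2-Addition to the vinylogous ester carbonyl followed by acidic hydrolysis with 1,3-carbonyl transposition (Stork–Danheiser sequence); the ketone has no α-hydrogen on the quaternary side, so addition is not undercut by enolisation.

Step 4
Reactants: 6 2,4,4-trimethyl-3-vinylcyclohex-2-en-1-one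
Product: 7 (S)-2,4,4-trimethyl-3-vinylcyclohex-2-en-1-ol
Conditions: (R)-Me-CBS oxazaborolidine (0.2 equiv), catecholborane, PhMe, −78 °C
Reagents that add atoms: none
Why: Oxazaborolidine-catalysed (CBS) reduction of an α-substituted cyclic enone; the catalyst binds the carbonyl lone pair on the CH2 side and delivers hydride to one face, setting the carbinol centre as S; catecholborane is used so that the vinyl group is not hydroborated.

Step 5
Reactants: 7 (S)-2,4,4-trimethyl-3-vinylcyclohex-2-en-1-ol; 8 but-2-ynoic acid
Product: 9 (S)-2,4,4-trimethyl-3-vinylcyclohex-2-en-1-yl but-2-ynoate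
Conditions: DCC, DMAP (cat.), CH2Cl2, −20 → 0 °C
Reagents that add atoms: none
Why: Carbodiimide esterification (Steglich) under neutral conditions, which should not ionise the allylic carbinol; the stereocentre is not touched.

Step 6
Reactants: 9 (S)-2,4,4-trimethyl-3-vinylcyclohex-2-en-1-yl but-2-ynoate
Product: 10 drima-5,8-dien-11,1α-olide
Conditions: PhMe (0.01 M), BHT (cat.), base-washed sealed tube, 170 °C
Reagents that add atoms: none
Why: A concerted thermal [4+2] cycloaddition between the electron-poor ynoate and the electron-rich diene C10=C5–C6=C7; the closest known reaction type is the intramolecular Diels–Alder reaction of ester-tethered dienyl alkynoates, which gives lactone-bridged cyclohexa-1,4-dienes. Ring B closes as a six-membered carbocycle through the two new bonds C9–C10 and C7–C8, and the five-membered lactone closes in the same event because the C9–C10 bond completes the circuit C1–O–C11–C9–C10. The short tether C1–O–C11 can bring C9 only to C10, so C8 must meet C7 and the regiochemistry is fixed. The one new stereocentre, C10, is controlled by the carbinol centre C1: the ester oxygen can hold the alkyne only over the diene face on which it stands, so C9 adds syn to O1, the lactone is cis-fused and the C10 methyl is β. An alkyne dienophile raises no endo/exo question. The step needs intramolecular reaction to win over dimerisation, which high dilution secures, and it needs the allylic ester to survive heating, which acid-free glass and a radical inhibitor should secure. The fully substituted diene terminus and the twisted s-cis diene are offset by the entropic advantage of the tether.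

Step 7
Reactants: 10 drima-5,8-dien-11,1α-olide
Product: 11 drima-5,8-diene-1α,11-diol
Conditions: LiAlH4, THF, 0 °C
Reagents that add atoms: none
Why: Hydride reduction of the unsaturated lactone to the allylic 1,4-diol; conjugate reduction is not expected because the β-carbon C8 is fully substituted.

Step 8
Reactants: 11 drima-5,8-diene-1α,11-diol
Product: 12 1α-hydroxydrima-5,8-dien-11-yl acetate
Conditions: Ac2O (1.1 equiv), pyridine, CH2Cl2, 0 °C
Reagents that add atoms: acetic anhydride, CC(=O)OC(C)=O
Why: Selective acylation of the primary allylic hydroxyl; the axial C1 hydroxyl next to quaternary C10 should not react at this temperature.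

Step 9
Reactants: 12 1α-hydroxydrima-5,8-dien-11-yl acetate
Product: 13 drima-1,5,8-trien-11-yl acetate
Conditions: Martin sulfurane Ph2S[OC(CF3)2Ph]2, CH2Cl2, rt
Reagents that add atoms: none
Why: Sulfurane-mediated dehydration by anti elimination; the axial 1α-oxygen has an antiperiplanar axial hydrogen on C2, and C10 has no hydrogen, so only the C1=C2 alkene can form.

Step 10
Reactants: 13 drima-1,5,8-trien-11-yl acetate
Product: 14 drima-5,8-dien-11-yl acetate
Conditions: 2-nitrobenzenesulfonylhydrazide, Et3N, CH2Cl2, rt
Reagents that add atoms: none
Why: Diimide reduction, which is strongly sensitive to alkene substitution; the cis-disubstituted C1=C2 alkene should be reduced while the hindered trisubstituted C5=C6 and tetrasubstituted C8=C9 alkenes are left, and diimide causes neither isomerisation nor allylic hydrogenolysis.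

Step 11
Reactants: 14 drima-5,8-dien-11-yl acetate
Product: 17 drim-8-ene-6α,11-diol, via C6 alkylborane 15 (not isolated), via 6α-hydroxy 11-acetate 16 (not isolated)
Conditions: BH3·THF, THF, 0 °C → rt; then 3 M NaOH, 30% H2O2, 0 → 40 °C
Reagents that add atoms: hydrogen peroxide, OO; borane–tetrahydrofuran, B.C1CCOC1 (boron only in 15)
Why: Hydroboration–oxidation; boron goes to the less substituted C6 and hydrogen to C5 by syn addition from the α face, anti to the syn-axial C19 and C20 methyls, which gives the trans ring fusion and the 6α-alcohol with retention. The tetrasubstituted alkene is inert, the alkaline peroxide also cleaves the allylic acetate, and only the C5 centre needs to be right because C6 is oxidised in step 16.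

Step 12
Reactants: 17 drim-8-ene-6α,11-diol
Product: 18 11-bromodrim-8-en-6α-ol
Conditions: CBr4 (1.05 equiv), PPh3, CH2Cl2, −20 °C
Reagents that add atoms: tetrabromomethane, BrC(Br)(Br)Br
Why: Appel bromination, selective for the primary allylic hydroxyl over the hindered secondary one; the bromide cannot cyclise onto O6 because that would require a bridgehead alkene, and it is used without storage.

Step 13
Reactants: 18 11-bromodrim-8-en-6α-ol; 8 but-2-ynoic acid
Product: 20 6α-hydroxy-16-norlabd-8-en-13-yn-15-oic acid, via dilithio but-2-ynoate 19 (not isolated)
Conditions: 8 (3 equiv), LDA (6 equiv), THF–HMPA, −78 °C; then 18, −78 → −20 °C; 1 M HCl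
Reagents that add atoms: none
Why: γ-Alkylation of the but-2-ynoic acid dianion by SN2 displacement at the primary allylic bromide, a known way to homologate allylic halides; attack at the fully substituted C8 is blocked, and the excess dianion absorbs the hydroxyl proton.

Step 14
Reactants: 20 6α-hydroxy-16-norlabd-8-en-13-yn-15-oic acid
Product: 21 methyl 6α-hydroxy-16-norlabd-8-en-13-yn-15-oate
Conditions: TMSCHN2, PhMe–MeOH (3:1), 0 °C
Reagents that add atoms: trimethylsilyldiazomethane, C[Si](C)(C)C=[N+]=[N-]
Why: Methyl esterification of the carboxylic acid through the diazonium ion pair under neutral conditions; the secondary alcohol is not methylated and the ynoate is not exposed to base.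

Step 15
Reactants: 21 methyl 6α-hydroxy-16-norlabd-8-en-13-yn-15-oate
Product: 22 methyl (13Z)-6α-hydroxylabda-8,13-dien-15-oate
Conditions: MeLi, CuI, THF, 0 °C (Me2CuLi, 3.5 equiv); then 21, −78 °C; MeOH then aq. NH4Cl at −78 °C
Reagents that add atoms: lithium dimethylcuprate, [Li+].C[Cu-]C
Why: Syn carbocupration of the ynoate places the methyl on C13 and copper on C14 on the same side; protonation at −78 °C with retention leaves the methyl cis to hydrogen, so C12 is cis to the ester (13Z). The low temperature prevents equilibration of the vinylcopper through the allenoate, and the excess reagent covers the free hydroxyl.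

Step 16
Reactants: 22 methyl (13Z)-6α-hydroxylabda-8,13-dien-15-oate
Product: 23 methyl (13Z)-6-oxolabda-8,13-dien-15-oate
Conditions: Dess–Martin periodinane, NaHCO3, CH2Cl2, 0 °C → rt
Reagents that add atoms: none
Why: Buffered periodinane oxidation of the secondary alcohol under near-neutral conditions, so the β,γ-unsaturated ketone is not drawn into conjugation and the trans-fused C5 centre is kept.

Step 17
Reactants: 23 methyl (13Z)-6-oxolabda-8,13-dien-15-oate
Product: 25 methyl (13Z)-7α-hydroxy-6-oxolabda-8,13-dien-15-oate, via potassium dienolate 24 (not isolated)
Conditions: KHMDS (1.1 equiv), THF, −78 °C; then 2-(phenylsulfonyl)-3-phenyloxaziridine, −78 °C; sat. NH4Cl at −78 °C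
Reagents that add atoms: 2-(phenylsulfonyl)-3-phenyloxaziridine, O=S(=O)(c1ccccc1)N1OC1c1ccccc1
Why: Enolate α-hydroxylation with an N-sulfonyloxaziridine; the allylic C7 protons are by far the most acidic, and the extended enolate reacts at C7 because the γ-carbon C9 is fully substituted and flanked by quaternary C10. Axial approach on the α face, which meets only the C5 hydrogen, should give the 7α-alcohol.

Step 18
Reactants: 25 methyl (13Z)-7α-hydroxy-6-oxolabda-8,13-dien-15-oate
Product: 26 methyl (13Z)-6β,7α-dihydroxylabda-8,13-dien-15-oate
Conditions: NaBH4, CeCl3·7H2O, MeOH, −78 → −40 °C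
Reagents that add atoms: none
Why: Luche reduction; the β face of the C6 carbonyl is closed by the syn-axial C19 and C20 methyls, so hydride should enter from the α face and give the axial 6β-alcohol. The enoate is not reduced, and the cold, weakly acidic medium leaves the α-ketol no time to transpose.

Step 19
Reactants: 26 methyl (13Z)-6β,7α-dihydroxylabda-8,13-dien-15-oate
Product: 27 (13Z)-labda-8,13-diene-6β,7α,15-triol
Conditions: DIBAL (5 equiv), CH2Cl2, −78 → 0 °C; Rochelle salt
Reagents that add atoms: none
Why: 1,2-Reduction of the conjugated ester to the allylic alcohol by an aluminium hydride, without conjugate reduction or change of alkene geometry; the two hydroxyls only consume reagent.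

Step 20
Reactants: 27 (13Z)-labda-8,13-diene-6β,7α,15-triol
Product: 28 (13Z)-6β-hydroxylabda-8,13-diene-7α,15-diyl diacetate
Conditions: Ac2O (2.5 equiv), pyridine, DMAP (cat.), CH2Cl2, 0 °C → rt
Reagents that add atoms: acetic anhydride, CC(=O)OC(C)=O
Why: Acylation of the primary C15 and the allylic C7 hydroxyls; the 6β-hydroxyl is syn-axial to two methyl groups and should not be acetylated under these conditions, and its trans-diaxial relation to O7 prevents acyl migration.

## Compound list

1 | 4,4-dimethylcyclohexane-1,3-dione | O=C1CCC(C)(C)C(=O)C1 | starting material
2 | 2,4,4-trimethylcyclohexane-1,3-dione (racemic, enolisable) | CC1C(=O)CCC(C)(C)C1=O | intermediate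
3 | 2-methylpropan-1-ol (isobutanol) | CC(C)CO | starting material
4 | 3-isobutoxy-2,6,6-trimethylcyclohex-2-en-1-one | CC(C)COC1=C(C)C(=O)C(C)(C)CC1 | intermediate
5 | 3-isobutoxy-2,6,6-trimethyl-1-vinylcyclohex-2-en-1-ol (racemic; present as its magnesium alkoxide) | CC(C)COC1=C(C)C(O)(C=C)C(C)(C)CC1 | intermediate
6 | 2,4,4-trimethyl-3-vinylcyclohex-2-en-1-one | C=CC1=C(C)C(=O)CCC1(C)C | intermediate
7 | (S)-2,4,4-trimethyl-3-vinylcyclohex-2-en-1-ol | O[C@H]1CCC(C)(C)C(C=C)=C1C | intermediate
8 | but-2-ynoic acid | CC#CC(O)=O | starting material
9 | (S)-2,4,4-trimethyl-3-vinylcyclohex-2-en-1-yl but-2-ynoate | CC#CC(=O)O[C@H]1CCC(C)(C)C(C=C)=C1C | intermediate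
10 | drima-5,8-dien-11,1α-olide (10β-methyl, cis-fused γ-lactone C1–O–C11(=O)–C9) | CC1=C2C(=O)O[C@H]3CCC(C)(C)C(=CC1)[C@@]23C | intermediate
11 | drima-5,8-diene-1α,11-diol | OCC1=C(C)CC=C2C(C)(C)CC[C@H](O)[C@]12C | intermediate
12 | 1α-hydroxydrima-5,8-dien-11-yl acetate | CC(=O)OCC1=C(C)CC=C2C(C)(C)CC[C@H](O)[C@]12C | intermediate
13 | drima-1,5,8-trien-11-yl acetate | CC(=O)OCC1=C(C)CC=C2C(C)(C)CC=C[C@]12C | intermediate
14 | drima-5,8-dien-11-yl acetate | CC(=O)OCC1=C(C)CC=C2C(C)(C)CCC[C@]12C | intermediate
15 | (11-acetoxydrim-8-en-6α-yl)borane (5α-H) | CC(=O)OCC1=C(C)C[C@H](B)[C@H]2C(C)(C)CCC[C@]12C | intermediate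
16 | 6α-hydroxydrim-8-en-11-yl acetate (5α-H) | CC(=O)OCC1=C(C)C[C@H](O)[C@H]2C(C)(C)CCC[C@]12C | intermediate
17 | drim-8-ene-6α,11-diol (5α-H, 10β-methyl) | OCC1=C(C)C[C@H](O)[C@H]2C(C)(C)CCC[C@]12C | intermediate
18 | 11-bromodrim-8-en-6α-ol | BrCC1=C(C)C[C@H](O)[C@H]2C(C)(C)CCC[C@]12C | intermediate
19 | dilithium salt of the but-2-ynoic acid dianion (lithium 4-lithiobut-2-ynoate) | [Li+].[Li+].[CH2-]C#CC(=O)[O-] | intermediate
20 | 6α-hydroxy-16-norlabd-8-en-13-yn-15-oic acid | OC(=O)C#CCCC1=C(C)C[C@H](O)[C@H]2C(C)(C)CCC[C@]12C | intermediate
21 | methyl 6α-hydroxy-16-norlabd-8-en-13-yn-15-oate | COC(=O)C#CCCC1=C(C)C[C@H](O)[C@H]2C(C)(C)CCC[C@]12C | intermediate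
22 | methyl (13Z)-6α-hydroxylabda-8,13-dien-15-oate | COC(=O)/C=C(/C)CCC1=C(C)C[C@H](O)[C@H]2C(C)(C)CCC[C@]12C | intermediate
23 | methyl (13Z)-6-oxolabda-8,13-dien-15-oate | COC(=O)/C=C(/C)CCC1=C(C)CC(=O)[C@H]2C(C)(C)CCC[C@]12C | intermediate
24 | potassium dienolate of 23 (O– on C6, C6=C7 and C8=C9) | COC(=O)/C=C(/C)CCC1=C(C)C=C([O-])[C@H]2C(C)(C)CCC[C@]12C.[K+] | intermediate
25 | methyl (13Z)-7α-hydroxy-6-oxolabda-8,13-dien-15-oate | COC(=O)/C=C(/C)CCC1=C(C)[C@H](O)C(=O)[C@H]2C(C)(C)CCC[C@]12C | intermediate
26 | methyl (13Z)-6β,7α-dihydroxylabda-8,13-dien-15-oate | COC(=O)/C=C(/C)CCC1=C(C)[C@H](O)[C@@H](O)[C@H]2C(C)(C)CCC[C@]12C | intermediate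
27 | (13Z)-labda-8,13-diene-6β,7α,15-triol | OC/C=C(/C)CCC1=C(C)[C@H](O)[C@@H](O)[C@H]2C(C)(C)CCC[C@]12C | intermediate
28 | (13Z)-6β-hydroxylabda-8,13-diene-7α,15-diyl diacetate | CC(=O)OC/C=C(/C)CCC1=C(C)[C@H](OC(C)=O)[C@@H](O)[C@H]2C(C)(C)CCC[C@]12C | target

## Step count and least certain steps

Total: 20 steps. Longest linear sequence: 20 steps, from 1 to 28. Compounds 3 and 8 are purchased, and 8 enters twice (steps 5 and 13).

**Step 6 (key step).** The reacting geometry requires the ester to turn into its less favoured conformation and the vinyl group to rotate against the C10 methyl. The cycloaddition may therefore be slow enough for thermal ionisation and elimination of the allylic ester, or intermolecular addition, to compete. The fallback activates the dienophile and brings in C17 afterwards. It sets out from 7, which would be esterified (DCC, DMAP) with 3-(p-tolylsulfonyl)prop-2-ynoic acid F1 to give (S)-2,4,4-trimethyl-3-vinylcyclohex-2-en-1-yl 3-(p-tolylsulfonyl)prop-2-ynoate F2. The sulfonyl alkyne is far more electron-poor and should cyclise near room temperature to 8-(p-tolylsulfonyl)-12-nordrima-5,8-dien-11,1α-olide F3. Conjugate addition of Me2CuLi at C8 with loss of sulfinate should then install the methyl group, and the route is rejoined at 10.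

**Step 17.** Three processes threaten this step: oxidation of the extended enolate at C9 instead of C7, attack from the β face, and transposition of the α-ketol to the conjugated 6-hydroxy-7-ketone during quench. The fallback sets C7 by an invertive epoxide opening and avoids an α-ketol altogether. It sets out from 23. The potassium enolate would be brominated with N-bromosuccinimide to methyl (13Z)-7α-bromo-6-oxolabda-8,13-dien-15-oate F4, the axial bromide being the preferred epimer. NaBH4/CeCl3·7H2O would give the trans-diaxial bromohydrin, methyl (13Z)-7α-bromo-6β-hydroxylabda-8,13-dien-15-oate F5. K2CO3 in methanol would close it to methyl (13Z)-6β,7β-epoxylabda-8,13-dien-15-oate F6. Dilute HClO4 in aqueous THF should open F6 at the allylic C7 from the α face, and the route is rejoined at 26.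

**Step 13.** The dianion is an ambident propargyl–allenyl nucleophile and may alkylate at its α-carbon to give an allenic acid. Free amide base may also cause 1,4-elimination of the allylic bromide. The fallback builds the ynoate in separate stages. It sets out from 18, which would be alkylated with lithiated 1-(trimethylsilyl)propyne (n-BuLi, THF, −78 °C), a propargyl nucleophile of reliable regiochemistry, to give 14-(trimethylsilyl)-15,16-dinorlabd-8-en-13-yn-6α-ol F7. K2CO3 in methanol would give the terminal alkyne 15,16-dinorlabd-8-en-13-yn-6α-ol F8. Double deprotonation (n-BuLi, 2.2 equiv) and carboxylation with CO2 would rejoin the route at 20.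

**Step 9.** The C1 hydroxyl is axial and neopentyl. If ionisation runs ahead of the anti elimination, a vinyl or methyl group could shift from C10, or conversion could stall at the alkoxysulfurane. The fallback uses a concerted syn elimination with no charged or radical intermediate. It sets out from 12, which would be converted (NaHMDS, CS2, then MeI, −78 °C) into O-(11-acetoxydrima-5,8-dien-1α-yl) S-methyl dithiocarbonate F9. Pyrolysis of F9 (Chugaev elimination, through the cis hydrogen on C2) would rejoin the route at 13.

**Step 2.** The alcohol may also condense at the hindered carbonyl, and the resulting regioisomeric enol ether would place the vinyl group on the wrong carbon in step 3. The fallback fixes the regiochemistry by construction. It sets out from 3 and 2-methylcyclohexane-1,3-dione F10, a symmetrical dione that can give only one enol ether, 3-isobutoxy-2-methylcyclohex-2-en-1-one F11. Two successive α'-methylations (LDA, MeI, −78 °C), through 3-isobutoxy-2,6-dimethylcyclohex-2-en-1-one F12, would rejoin the route at 4 and make steps 1 and 2 unnecessary.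

## Further compounds

F1 | step 6 | 3-(p-tolylsulfonyl)prop-2-ynoic acid (input of the fallback) | Cc1ccc(cc1)S(=O)(=O)C#CC(O)=O
F2 | step 6 | (S)-2,4,4-trimethyl-3-vinylcyclohex-2-en-1-yl 3-(p-tolylsulfonyl)prop-2-ynoate | Cc1ccc(cc1)S(=O)(=O)C#CC(=O)O[C@H]1CCC(C)(C)C(C=C)=C1C
F3 | step 6 | 8-(p-tolylsulfonyl)-12-nordrima-5,8-dien-11,1α-olide | Cc1ccc(cc1)S(=O)(=O)C1=C2C(=O)O[C@H]3CCC(C)(C)C(=CC1)[C@@]23C
F4 | step 17 | methyl (13Z)-7α-bromo-6-oxolabda-8,13-dien-15-oate | COC(=O)/C=C(/C)CCC1=C(C)[C@H](Br)C(=O)[C@H]2C(C)(C)CCC[C@]12C
F5 | step 17 | methyl (13Z)-7α-bromo-6β-hydroxylabda-8,13-dien-15-oate | COC(=O)/C=C(/C)CCC1=C(C)[C@H](Br)[C@@H](O)[C@H]2C(C)(C)CCC[C@]12C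
F6 | step 17 | methyl (13Z)-6β,7β-epoxylabda-8,13-dien-15-oate | COC(=O)/C=C(/C)CCC1=C(C)[C@H]3O[C@H]3[C@H]2C(C)(C)CCC[C@]12C
F7 | step 13 | 14-(trimethylsilyl)-15,16-dinorlabd-8-en-13-yn-6α-ol | C[Si](C)(C)C#CCCC1=C(C)C[C@H](O)[C@H]2C(C)(C)CCC[C@]12C
F8 | step 13 | 15,16-dinorlabd-8-en-13-yn-6α-ol | C#CCCC1=C(C)C[C@H](O)[C@H]2C(C)(C)CCC[C@]12C
F9 | step 9 | O-(11-acetoxydrima-5,8-dien-1α-yl) S-methyl dithiocarbonate | CC(=O)OCC1=C(C)CC=C2C(C)(C)CC[C@H](OC(=S)SC)[C@]12C
F10 | step 2 | 2-methylcyclohexane-1,3-dione (input of the fallback) | CC1C(=O)CCCC1=O
F11 | step 2 | 3-isobutoxy-2-methylcyclohex-2-en-1-one | CC(C)COC1=C(C)C(=O)CCC1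
F12 | step 2 | 3-isobutoxy-2,6-dimethylcyclohex-2-en-1-one (racemic) | CC(C)COC1=C(C)C(=O)C(C)CC1
A1 | alternative 1 | (13Z)-6β,7α-bis(triethylsilyloxy)-15-(tert-butyldimethylsilyloxy)labda-8,13-diene | CC(C)(C)[Si](C)(C)OC/C=C(/C)CCC1=C(C)[C@H](O[Si](CC)(CC)CC)[C@@H](O[Si](CC)(CC)CC)[C@H]2C(C)(C)CCC[C@]12C
A2 | alternative 1 | metathesis triene: 1,3,3-trimethylcyclohexane carrying on C10 the 1-methylene-(4Z)-6-(tert-butyldimethylsilyloxy)-4-methylhex-4-enyl group and on C5 the 1,2-bis(triethylsilyloxy)-3-methylbut-3-enyl group, configured as in the target | CC(C)(C)[Si](C)(C)OC/C=C(/C)CCC(=C)[C@@]1(C)CCCC(C)(C)[C@@H]1[C@H](O[Si](CC)(CC)CC)[C@@H](O[Si](CC)(CC)CC)C(C)=C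
A3 | alternative 2 | 2,6-dimethyl-1,4-benzoquinone | CC1=CC(=O)C=C(C)C1=O
A4 | alternative 2 | 4-methylpenta-1,3-diene | C=CC=C(C)C
A5 | alternative 2 | cis-2,5,5,8a-tetramethyl-4a,5,8,8a-tetrahydronaphthalene-1,4-dione | O=C1C(C)=CC(=O)[C@@H]2C(C)(C)C=CC[C@]12C
A6 | alternative 3 | methyl (E)-4-bromo-2-(2-formyl-1,3,3-trimethylcyclohexyl)-3-methylbut-2-enoate, C5 and C10 as in the target | COC(=O)/C(=C(\C)CBr)[C@@]1(C)CCCC(C)(C)[C@@H]1C=O
A7 | alternative 3 | methyl 6α-hydroxydrim-8-en-11-oate | COC(=O)C1=C(C)C[C@H](O)[C@H]2C(C)(C)CCC[C@]12C
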